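**Retrosynthetic overview**

1. Last step: the spiroketal is made from a cyclobutyl silyl peroxide. Ring A (the oxolane O1–C2–C3–C4–C5 that carries the long chain) arises from the cyclobutane by insertion of the peroxide oxygen into ring bond C1–C2 (four atoms to five); ring B (the methyl oxolane) closes in the same operation by addition of the side-chain OH to the oxocarbenium carbon.
2. Enabling feature: an O–O bond on cyclobutane C1, which also carries the (S)-3-hydroxybutyl arm, next to ring carbon C2, the secondary (S)-stereocentre that carries the hexyl–phthalide chain. The strained C1–C2 σ bond antiperiplanar to O–O migrates to oxygen with retention.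
3. Peroxide ⇐ alkylidenecyclobutane (cobalt-hydride hydrogen-atom transfer, O2) ⇐ methylenecyclobutane + (S)-pent-4-en-2-ol (cross-metathesis) ⇐ cyclobutanone (methylenation).
4. Chain: (S)-2-(pent-4-enyl)cyclobutanone (RAMP-hydrazone alkylation of cyclobutanone) + (R)-3-allyl-5,7-dimethoxyphthalide (cross-metathesis, then hydrogenation).
5. Order of rings: arene and cyclobutane are bought; the phthalide lactone is closed first (asymmetric allylboration, anionic carbamoyl shift); rings A and B form together in the last step.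

Key step: step 13

**Remarks on the chemistry**

- Cyclobutane locants used below: C1 is the carbon bearing the carbonyl, alkylidene or peroxide group; C2 is the neighbouring stereocentre bearing the chain.
- The alkylidenecyclobutane is used as an E/Z mixture and the silyl peroxide as a mixture of epimers at C1, because both elements are erased in the following step; the SMILES show the isomer expected to predominate.
- The spiro centre of a 1,6-dioxaspiro[4.4]nonane equilibrates under acid with little intrinsic bias, so the last step is expected to give both spiro epimers; the (R)-spiro compound is the target and the other epimer is recycled by re-equilibration.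

**Route**

Step 1
Reactants: 1 cyclobutanone; 2 (R)-1-amino-2-(methoxymethyl)pyrrolidine (RAMP)
Product: 3 (R)-N-cyclobutylidene-2-(methoxymethyl)pyrrolidin-1-amine
Conditions: CH2Cl2, MgSO4, rt
Reagents that add atoms: none
Why: Condensation of the strained, electrophilic ketone with the N-amino auxiliary (hydrazone formation) needs no catalyst, forms no stereocentre and leaves the (R)-centre of the auxiliary untouched.

Step 2
Reactants: 3 (R)-N-cyclobutylidene-2-(methoxymethyl)pyrrolidin-1-amine; 4 5-bromopent-1-ene
Product: 6 (R)-2-(methoxymethyl)-N-[(2S)-2-(pent-4-en-1-yl)cyclobutylidene]pyrrolidin-1-amine, via lithium azaenolate 5 (not isolated)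
Conditions: LiN(i-Pr)2 (LDA, 1.1 equiv), THF, 0 °C; then 4 (1.2 equiv), −100 °C → rt
Reagents that add atoms: none
Why: Enders SAMP/RAMP hydrazone alkylation: the lithium of azaenolate 5 is chelated by the methoxymethyl arm, so the primary bromide attacks one diastereotopic face, and by analogy with cyclic ketones (SAMP gives the R α-centre when the ring outranks the new group) RAMP should give the (S)-centre at C2.

Step 3
Reactants: 6 (R)-2-(methoxymethyl)-N-[(2S)-2-(pent-4-en-1-yl)cyclobutylidene]pyrrolidin-1-amine
Product: 7 (S)-2-(pent-4-en-1-yl)cyclobutan-1-one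
Conditions: saturated aq. oxalic acid, Et2O, rt, two-phase
Reagents that add atoms: water (O)
Why: Two-phase oxalic acid hydrolysis of the hydrazone is a mild cleavage that should not enolise the ketone, tolerates the terminal alkene (ozonolytic cleavage would not) and returns the auxiliary; the C2 centre is not touched.

Step 4
Reactants: 8 3,5-dimethoxybenzaldehyde
Product: 10 (R)-1-(3,5-dimethoxyphenyl)but-3-en-1-ol, via pinacol borate ester 9 (not isolated)
Conditions: allylB(pin) (1.2 equiv), (R)-3,3'-bis(2,4,6-triisopropylphenyl)-1,1'-binaphthyl-2,2'-diyl hydrogen phosphate ((R)-TRIP, 5 mol %), toluene, −30 °C; aqueous work-up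
Reagents that add atoms: allylboronic acid pinacol ester (C=CCB1OC(C)(C)C(C)(C)O1)
Why: Chiral-phosphoric-acid-catalysed asymmetric allylboration through a chair six-membered transition state, in which the (R)-catalyst binds the boronate oxygen and the formyl hydrogen, should deliver allyl to the Re face of the aryl aldehyde and set the (R)-carbinol centre that becomes C3 of the phthalide.

Step 5
Reactants: 10 (R)-1-(3,5-dimethoxyphenyl)but-3-en-1-ol
Product: 11 (R)-1-(3,5-dimethoxyphenyl)but-3-en-1-yl N,N-diethylcarbamate
Conditions: NaH, Et2NCOCl, THF, 0 °C → rt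
Reagents that add atoms: diethylcarbamoyl chloride (CCN(CC)C(=O)Cl)
Why: O-carbamoylation of the sodium alkoxide is a simple acyl transfer at oxygen that installs the future lactone carbonyl carbon without touching the stereocentre.

Step 6
Reactants: 11 (R)-1-(3,5-dimethoxyphenyl)but-3-en-1-yl N,N-diethylcarbamate
Product: 12 (R)-1-(2-bromo-3,5-dimethoxyphenyl)but-3-en-1-yl N,N-diethylcarbamate
Conditions: NBS (1.05 equiv), MeCN, 0 °C, dark
Reagents that add atoms: N-bromosuccinimide (O=C1CCC(=O)N1Br)
Why: Electrophilic aromatic bromination goes to the ring position ortho to the side chain and para to one methoxy group rather than to the hindered position between both methoxy groups, and under polar, dark conditions the electron-rich arene reacts much faster than the isolated alkene.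

Step 7
Reactants: 12 (R)-1-(2-bromo-3,5-dimethoxyphenyl)but-3-en-1-yl N,N-diethylcarbamate
Product: 15 (R)-3-allyl-5,7-dimethoxyisobenzofuran-1(3H)-one, via aryllithium 13 (not isolated), via hydroxy amide 14 (not isolated)
Conditions: t-BuLi (2.1 equiv), THF, −78 °C; then 2 M HCl, rt
Reagents that add atoms: none
Why: Bromine–lithium exchange gives aryllithium 13, which attacks the carbamate carbonyl through a five-membered transition state (anionic 1,4-carbamoyl O-to-C shift, a Parham-type cyclisation), and hydroxy amide 14 lactonises under acid with loss of diethylamine; the benzylic C–O bond is never broken, so the (R)-centre is retained.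

Step 8
Reactants: 7 (S)-2-(pent-4-en-1-yl)cyclobutan-1-one; 15 (R)-3-allyl-5,7-dimethoxyisobenzofuran-1(3H)-one
Product: 16 (R)-5,7-dimethoxy-3-{(E)-6-[(S)-2-oxocyclobutyl]hex-2-en-1-yl}isobenzofuran-1(3H)-one
Conditions: second-generation Grubbs catalyst RuCl2(=CHPh)(H2IMes)(PCy3) (5 mol %), 7 (2.5 equiv), CH2Cl2, 40 °C, argon sweep
Reagents that add atoms: none
Why: Olefin cross-metathesis of two unhindered terminal alkenes joins the fragments with loss of ethylene; no stereocentre is formed, the alkene geometry is irrelevant because step 9 saturates it, and the excess of 7 limits homodimerisation of 15.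

Step 9
Reactants: 16 (R)-5,7-dimethoxy-3-{(E)-6-[(S)-2-oxocyclobutyl]hex-2-en-1-yl}isobenzofuran-1(3H)-one
Product: 17 (R)-5,7-dimethoxy-3-{6-[(S)-2-oxocyclobutyl]hexyl}isobenzofuran-1(3H)-one
Conditions: H2 (1 atm), 10% Pd/C, EtOAc, rt
Reagents that add atoms: none
Why: Heterogeneous catalytic hydrogenation reduces the 1,2-disubstituted alkene under conditions that should leave the cyclobutanone, the lactone and the aryl ethers untouched and epimerise neither stereocentre.

Step 10
Reactants: 17 (R)-5,7-dimethoxy-3-{6-[(S)-2-oxocyclobutyl]hexyl}isobenzofuran-1(3H)-one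
Product: 18 (R)-5,7-dimethoxy-3-{6-[(S)-2-methylenecyclobutyl]hexyl}isobenzofuran-1(3H)-one
Conditions: Zn, CH2Br2, TiCl4, THF/CH2Cl2, 0 °C → rt
Reagents that add atoms: dibromomethane (BrCBr)
Why: Takai–Lombardo methylenation uses a non-basic gem-dimetallic reagent that attacks ketones but not lactones, so the exocyclic methylene is installed without enolisation and the (S)-centre at C2 is kept.

Step 11
Reactants: 18 (R)-5,7-dimethoxy-3-{6-[(S)-2-methylenecyclobutyl]hexyl}isobenzofuran-1(3H)-one; 19 (S)-pent-4-en-2-ol
Product: 20 (R)-3-{6-[(S,E)-2-((S)-3-hydroxybutylidene)cyclobutyl]hexyl}-5,7-dimethoxyisobenzofuran-1(3H)-one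
Conditions: second-generation Hoveyda–Grubbs catalyst RuCl2(H2IMes)(=CH–C6H4-2-O-i-Pr) (10 mol %), 19 (4 equiv), CH2Cl2, 40 °C
Reagents that add atoms: none
Why: Olefin cross-metathesis of the strained 1,1-disubstituted methylenecyclobutane with an excess of terminal alkene 19 should give the trisubstituted alkylidenecyclobutane; both geometric isomers are usable because step 12 destroys the double bond, and the (S)-carbinol centre comes unchanged from 19.

Step 12
Reactants: 20 (R)-3-{6-[(S,E)-2-((S)-3-hydroxybutylidene)cyclobutyl]hexyl}-5,7-dimethoxyisobenzofuran-1(3H)-one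
Product: 21 (R)-3-{6-[(1S,2R)-2-((S)-3-hydroxybutyl)-2-(triethylsilylperoxy)cyclobutyl]hexyl}-5,7-dimethoxyisobenzofuran-1(3H)-one
Conditions: Co(thd)2 [bis(2,2,6,6-tetramethylheptane-3,5-dionato)cobalt] (10 mol %), Et3SiH (3 equiv), O2 (1 atm), ClCH2CH2Cl, rt
Reagents that add atoms: dioxygen (O=O); triethylsilane (CC[SiH](CC)CC)
Why: Mukaiyama–Isayama silylperoxidation: a cobalt hydride transfers a hydrogen atom to the less substituted alkene carbon, the tertiary cyclobutyl radical at C1 is trapped by O2 and the cobalt peroxide is silylated; C2 is not involved, and the configuration of the new peroxide carbon (O2 should approach mainly anti to the C2 chain) is irrelevant because C1 becomes planar in step 13.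

Step 13
Reactants: 21 (R)-3-{6-[(1S,2R)-2-((S)-3-hydroxybutyl)-2-(triethylsilylperoxy)cyclobutyl]hexyl}-5,7-dimethoxyisobenzofuran-1(3H)-one
Product: 23 (3R)-5,7-dimethoxy-3-{6-[(2S,5R,7S)-7-methyl-1,6-dioxaspiro[4.4]nonan-2-yl]hexyl}isobenzofuran-1(3H)-one, via oxocarbenium ion 22 (not isolated)
Conditions: BF3·OEt2 (1.2 equiv), CH2Cl2, −78 → 0 °C; then sat. aq. NaHCO3; HPLC separation of the spiro epimers
Reagents that add atoms: none
Why: Proposed new method: BF3 activates the distal, silylated peroxide oxygen of 21 and the O–O bond ionises with concerted 1,2-shift of the antiperiplanar ring bond C1–C2 to oxygen (a Hock/Criegee rearrangement), so the cyclobutane expands to the five-membered cyclic oxocarbenium ion 22 with release of most of the four-ring strain, and the pendant (S)-carbinol then adds to 22 to give the spiroketal; the closest known reaction types are the Hock cleavage of tertiary hydroperoxides, the Criegee rearrangement of peresters and the Baeyer–Villiger oxidation of 2-alkylcyclobutanones, none of which has been used to turn a cyclobutyl peroxide into a spiroketal. Ring A closes by ring expansion of the carbocycle through carbon-to-oxygen migration, and ring B closes by 5-exo-trig addition of the hydroxyl group to the oxocarbenium carbon. The O–CH centre of ring A is controlled by the substrate, because the migrating carbon C2 keeps its configuration (retention, as in Baeyer–Villiger and Criegee shifts), so (S)-C2 of the cyclobutane becomes the (S)-centre of ring A whatever the configuration at C1. The spiro centre is set under thermodynamic control by acid equilibration of the ketal; both epimers of a 1,6-dioxaspiro[4.4]nonane have the same anomeric stabilisation, so little bias is expected, and the (R)-spiro epimer 23 is to be separated while the other epimer is re-subjected to the acid. The selectivity the step needs is migration of C2 rather than of C4 or of the side-chain CH2: the secondary ring carbon has the higher migratory aptitude, and only a ring-bond shift releases strain, which disfavours the side-chain shift.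

**Compound list**

1 | cyclobutanone | O=C1CCC1 | starting material
2 | (R)-1-amino-2-(methoxymethyl)pyrrolidine (RAMP) | COC[C@H]1CCCN1N | starting material
3 | (R)-N-cyclobutylidene-2-(methoxymethyl)pyrrolidin-1-amine | COC[C@H]1CCCN1N=C1CCC1 | intermediate
4 | 5-bromopent-1-ene | C=CCCCBr | starting material
5 | lithium azaenolate of 3 | COC[C@H]1CCCN1N([Li])C1=CCC1 | intermediate
6 | (R)-2-(methoxymethyl)-N-[(2S)-2-(pent-4-en-1-yl)cyclobutylidene]pyrrolidin-1-amine (E-hydrazone drawn) | COC[C@H]1CCCN1/N=C1\CC[C@@H]1CCCC=C | intermediate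
7 | (S)-2-(pent-4-en-1-yl)cyclobutan-1-one | C=CCCC[C@H]1CCC1=O | intermediate
8 | 3,5-dimethoxybenzaldehyde | COc1cc(C=O)cc(OC)c1 | starting material
9 | (R)-2-{[1-(3,5-dimethoxyphenyl)but-3-en-1-yl]oxy}-4,4,5,5-tetramethyl-1,3,2-dioxaborolane | C=CC[C@@H](OB1OC(C)(C)C(C)(C)O1)c1cc(OC)cc(OC)c1 | intermediate
10 | (R)-1-(3,5-dimethoxyphenyl)but-3-en-1-ol | C=CC[C@@H](O)c1cc(OC)cc(OC)c1 | intermediate
11 | (R)-1-(3,5-dimethoxyphenyl)but-3-en-1-yl N,N-diethylcarbamate | C=CC[C@@H](OC(=O)N(CC)CC)c1cc(OC)cc(OC)c1 | intermediate
12 | (R)-1-(2-bromo-3,5-dimethoxyphenyl)but-3-en-1-yl N,N-diethylcarbamate | C=CC[C@@H](OC(=O)N(CC)CC)c1cc(OC)cc(OC)c1Br | intermediate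
13 | (R)-1-(2-lithio-3,5-dimethoxyphenyl)but-3-en-1-yl N,N-diethylcarbamate | C=CC[C@@H](OC(=O)N(CC)CC)c1cc(OC)cc(OC)c1[Li] | intermediate
14 | (R)-N,N-diethyl-2-(1-hydroxybut-3-en-1-yl)-4,6-dimethoxybenzamide | C=CC[C@@H](O)c1cc(OC)cc(OC)c1C(=O)N(CC)CC | intermediate
15 | (R)-3-allyl-5,7-dimethoxyisobenzofuran-1(3H)-one | COc1cc(OC)c2c(c1)[C@@H](CC=C)OC2=O | intermediate
16 | (R)-5,7-dimethoxy-3-{(E)-6-[(S)-2-oxocyclobutyl]hex-2-en-1-yl}isobenzofuran-1(3H)-one | COc1cc(OC)c2c(c1)[C@@H](C/C=C/CCC[C@H]1CCC1=O)OC2=O | intermediate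
17 | (R)-5,7-dimethoxy-3-{6-[(S)-2-oxocyclobutyl]hexyl}isobenzofuran-1(3H)-one | COc1cc(OC)c2c(c1)[C@@H](CCCCCC[C@H]1CCC1=O)OC2=O | intermediate
18 | (R)-5,7-dimethoxy-3-{6-[(S)-2-methylenecyclobutyl]hexyl}isobenzofuran-1(3H)-one | COc1cc(OC)c2c(c1)[C@@H](CCCCCC[C@H]1CCC1=C)OC2=O | intermediate
19 | (S)-pent-4-en-2-ol | C=CC[C@H](C)O | starting material
20 | (R)-3-{6-[(S,E)-2-((S)-3-hydroxybutylidene)cyclobutyl]hexyl}-5,7-dimethoxyisobenzofuran-1(3H)-one (E isomer drawn, Z isomer also used) | COc1cc(OC)c2c(c1)[C@@H](CCCCCC[C@H]1CC/C1=C\C[C@H](C)O)OC2=O | intermediate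
21 | (R)-3-{6-[(1S,2R)-2-((S)-3-hydroxybutyl)-2-(triethylsilylperoxy)cyclobutyl]hexyl}-5,7-dimethoxyisobenzofuran-1(3H)-one (epimer at the peroxide carbon also used) | COc1cc(OC)c2c(c1)[C@@H](CCCCCC[C@H]1CC[C@]1(CC[C@H](C)O)OO[Si](CC)(CC)CC)OC2=O | intermediate
22 | (5S)-2-[(S)-3-hydroxybutyl]-5-{6-[(R)-5,7-dimethoxy-3-oxo-1,3-dihydroisobenzofuran-1-yl]hexyl}-4,5-dihydro-3H-furan-1-ium | COc1cc(OC)c2c(c1)[C@@H](CCCCCC[C@H]1CCC(CC[C@H](C)O)=[O+]1)OC2=O | intermediate
23 | (3R)-5,7-dimethoxy-3-{6-[(2S,5R,7S)-7-methyl-1,6-dioxaspiro[4.4]nonan-2-yl]hexyl}isobenzofuran-1(3H)-one | COc1cc(OC)c2c(c1)[C@@H](CCCCCC[C@H]1CC[C@@]3(CC[C@H](C)O3)O1)OC2=O | target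

**Step count and risks**

Total step count: 13. Longest linear sequence: 10 steps (from 8 through steps 4–7 and 8–13 to 23).

The three steps most likely to fail:

1. Step 13 (proposed new method). What may go wrong: migration of the wrong bond (C1–C4 or the side-chain CH2) to oxygen, ionisation of the C1–O bond instead of the O–O bond with cyclobutyl-cation rearrangements, and equilibration of the spiro centre to a mixture poor in the wanted epimer.
Fallback, known chemistry, setting out from 7 and coming back to the route at 23: Baeyer–Villiger oxidation of 7 with 30% H2O2 in CF3CH2OH at rt (the more substituted carbon migrates with retention; the terminal alkene is not epoxidised) should give (S)-5-(pent-4-en-1-yl)oxolan-2-one F1. In parallel, commercial (S)-butane-1,3-diol is iodinated at the primary hydroxyl (PPh3, I2, imidazole, 0 °C) to (S)-4-iodobutan-2-ol F2 and silylated (TBSCl, imidazole, DMF) to (S)-tert-butyl[(4-iodobutan-2-yl)oxy]dimethylsilane F3. Iodine–lithium exchange (t-BuLi, Et2O, −78 °C) gives (S)-[3-(tert-butyldimethylsilyloxy)butyl]lithium F4, which is added to F1 at −78 °C to give (2S,8S)-2-(tert-butyldimethylsilyloxy)-8-hydroxytridec-12-en-5-one F5 (in equilibrium with its lactol). CSA in MeOH/CH2Cl2 removes the silyl group and closes the ketal to (2S,5R,7S)-7-methyl-2-(pent-4-en-1-yl)-1,6-dioxaspiro[4.4]nonane F6 together with its spiro epimer. Cross-metathesis of F6 with 15 (second-generation Grubbs catalyst, CH2Cl2, 40 °C) gives (R)-5,7-dimethoxy-3-{(E)-6-[(2S,5R,7S)-7-methyl-1,6-dioxaspiro[4.4]nonan-2-yl]hex-2-en-1-yl}isobenzofuran-1(3H)-one F7, and hydrogenation (H2, Pd/C, EtOAc) gives 23.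

2. Step 11. What may go wrong: slow metathesis at the hindered 1,1-disubstituted alkene, homodimerisation of 19 consuming the catalyst, and ruthenium-hydride migration of the exocyclic double bond into the four-membered ring towards C2.
Fallback, setting out from 7 and coming back at 20, with a Wittig reaction and a chemoselective hydrogenation in place of the second metathesis: commercial (S)-butane-1,3-diol is brominated at the primary hydroxyl (PPh3, CBr4, CH2Cl2, 0 °C) to (S)-4-bromobutan-2-ol F8, which with PPh3 in refluxing MeCN gives (S)-(3-hydroxybutyl)triphenylphosphonium bromide F9. Double deprotonation with KN(SiMe3)2 (2 equiv, THF, −78 °C) gives the potassium oxido ylide F10, and Wittig olefination of 7 at −78 °C gives (S)-4-[(S)-2-(pent-4-en-1-yl)cyclobutylidene]butan-2-ol F11 as an E/Z mixture. Cross-metathesis of the terminal alkene of F11 with 15 (second-generation Grubbs catalyst; the trisubstituted exocyclic alkene should be inert) gives (R)-3-{(E)-6-[(S)-2-((S)-3-hydroxybutylidene)cyclobutyl]hex-2-en-1-yl}-5,7-dimethoxyisobenzofuran-1(3H)-one F12. Hydrogenation with RhCl(PPh3)3 and H2 in benzene/EtOH should saturate only the 1,2-disubstituted alkene and give 20.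

3. Step 12. What may go wrong: reversible hydrogen-atom transfer moving the double bond into the ring towards C2 and eroding its configuration, and over-reduction of the peroxide to the tertiary alcohol by the silane.
Fallback, setting out from 20 and coming back at 23 through 22, with a pericyclic oxygenation in place of the radical one: Schenck ene reaction of 20 with singlet oxygen (O2, visible light, tetraphenylporphyrin, CH2Cl2, 0 °C) should bond oxygen to C1 and shift the double bond into the side chain, because abstraction of a ring hydrogen would give a cyclobutene, and so give (R)-3-{6-[(1S)-2-hydroperoxy-2-((S,E)-3-hydroxybut-1-en-1-yl)cyclobutyl]hexyl}-5,7-dimethoxyisobenzofuran-1(3H)-one F13. Diimide (potassium azodicarboxylate, AcOH, MeOH, 0 °C → rt) reduces the C=C bond and leaves the O–O bond, giving (R)-3-{6-[(1S)-2-hydroperoxy-2-((S)-3-hydroxybutyl)cyclobutyl]hexyl}-5,7-dimethoxyisobenzofuran-1(3H)-one F14. Under the conditions of step 13, F14 should lose water in the same carbon-to-oxygen shift and give 23 by way of 22.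

Further compounds
F1 | step 13 | (S)-5-(pent-4-en-1-yl)oxolan-2-one | C=CCCC[C@H]1CCC(=O)O1
F2 | step 13 | (S)-4-iodobutan-2-ol | C[C@H](O)CCI
F3 | step 13 | (S)-tert-butyl[(4-iodobutan-2-yl)oxy]dimethylsilane | C[C@H](O[Si](C)(C)C(C)(C)C)CCI
F4 | step 13 | (S)-[3-(tert-butyldimethylsilyloxy)butyl]lithium | C[C@H](O[Si](C)(C)C(C)(C)C)CC[Li]
F5 | step 13 | (2S,8S)-2-(tert-butyldimethylsilyloxy)-8-hydroxytridec-12-en-5-one | C=CCCC[C@H](O)CCC(=O)CC[C@H](C)O[Si](C)(C)C(C)(C)C
F6 | step 13 | (2S,5R,7S)-7-methyl-2-(pent-4-en-1-yl)-1,6-dioxaspiro[4.4]nonane | C=CCCC[C@H]1CC[C@@]2(CC[C@H](C)O2)O1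
F7 | step 13 | (R)-5,7-dimethoxy-3-{(E)-6-[(2S,5R,7S)-7-methyl-1,6-dioxaspiro[4.4]nonan-2-yl]hex-2-en-1-yl}isobenzofuran-1(3H)-one | COc1cc(OC)c2c(c1)[C@@H](C/C=C/CCC[C@H]1CC[C@@]3(CC[C@H](C)O3)O1)OC2=O
F8 | step 11 | (S)-4-bromobutan-2-ol | C[C@H](O)CCBr
F9 | step 11 | (S)-(3-hydroxybutyl)triphenylphosphonium bromide | C[C@H](O)CC[P+](c1ccccc1)(c1ccccc1)c1ccccc1.[Br-]
F10 | step 11 | potassium (S)-4-(triphenyl-λ5-phosphanylidene)butan-2-olate | C[C@H]([O-])CC=P(c1ccccc1)(c1ccccc1)c1ccccc1.[K+]
F11 | step 11 | (S)-4-[(S)-2-(pent-4-en-1-yl)cyclobutylidene]butan-2-ol (E isomer drawn) | C=CCCC[C@H]1CC/C1=C\C[C@H](C)O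
F12 | step 11 | (R)-3-{(E)-6-[(S)-2-((S)-3-hydroxybutylidene)cyclobutyl]hex-2-en-1-yl}-5,7-dimethoxyisobenzofuran-1(3H)-one | COc1cc(OC)c2c(c1)[C@@H](C/C=C/CCC[C@H]1CC/C1=C\C[C@H](C)O)OC2=O
F13 | step 12 | (R)-3-{6-[(1S)-2-hydroperoxy-2-((S,E)-3-hydroxybut-1-en-1-yl)cyclobutyl]hexyl}-5,7-dimethoxyisobenzofuran-1(3H)-one (both epimers at the hydroperoxide carbon) | COc1cc(OC)c2c(c1)[C@@H](CCCCCC[C@H]1CCC1(OO)/C=C/[C@H](C)O)OC2=O
F14 | step 12 | (R)-3-{6-[(1S)-2-hydroperoxy-2-((S)-3-hydroxybutyl)cyclobutyl]hexyl}-5,7-dimethoxyisobenzofuran-1(3H)-one (both epimers at the hydroperoxide carbon) | COc1cc(OC)c2c(c1)[C@@H](CCCCCC[C@H]1CCC1(CC[C@H](C)O)OO)OC2=O
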